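The constants on hand are charges, so the one quantity worth carrying is what a given charge of catalyst can buy.

| setting | maple | flask |
|---|---|---|
| starting material | 0.55 M | 0.55 M |
| reagent | 0.60 equiv | 0.600 equiv |
| free catalyst | 0.11 mol% | 0.11 mol% |
| impurity | 0.11 mM | 0.11 mM |
| remark | the very flask that is asked about, followed so far |  |
| time |  | 2.0 h |

maple run (percent of the starting material charged)

| time / min | product / % | starting material / % |
|---|---|---|
| 6.00 | 8.9 | 89.5 |
| 10.0 | 14.5 | 84.4 |
| 20.0 | 22.6 | 77.0 |
| 40.0 | 30.3 | 70.5 |
| 80.0 | 34.4 | 63.0 |

(readings scatter by 1 percentage point)

- autumn: at 2.0 h add free catalyst, 100 % of the amount charged, then wait 40 min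
- midnight: at 2.0 h take out 90 % of the product then present, then wait 40 min
- summer: change nothing and wait 40 min more
- dawn: at 2.0 h add reagent, 100 % of the amount charged, then wait 40 min

- product taken out counts as made
- additions bring no volume worth counting

- product, in percent of the starting material first charged, at 2.0 h
- what to do for the largest gain in product; "none" if nothing gains more than 2 percentage points (autumn / midnight / summer / dawn / none)
- product present, with what was taken out counted in, in percent of the starting material first charged, after midnight
- product present, with what was taken out counted in, in percent of the starting material first charged, after dawn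

1. In the maple run, c(free catalyst) is charged at 0.605 mM, and c(impurity), at 0.11 mM, equals 18.2 % of that.

2. Product gain per minute in the maple run falls between the last two intervals with a decay time of 22.7 min, as a reading. The tail after 80.0 min therefore adds 0.96 percentage points, and my estimate for 2.0 h is 35.4 %.

3. Objection: that curve does not say why product stops. An equilibrium and a dying catalyst can draw much the same shape.

4. A scale answers it. The catalyst budget n (turnover number), product made per catalyst charged, reads 313. Zero on the scale is a stop at equilibrium, where a second dose gains nothing. One is a dying catalyst whose second dose earns the first budget again, 34 points.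

5. Objection: the readings place this flask nowhere on that scale. My bet is a dying catalyst, on thin grounds: the loading is small, and impurity stands at a visible share of it. So I choose autumn, and expect midnight and dawn to stay within the scatter of the estimate.

6. The forecast gives 35.7 % (34.5 % to 37 %), chooses dawn, and puts midnight at 44.5 % (36 % to 47 %) and dawn at 55.5 % (37 % to 58.5 %). It differs from my bet: “I lean towards equilibrium, hence wide ranges”.

7. The flask gives 35.4 % at 2.0 h. Autumn gains 16 points, more than any other option, while midnight ends at 35.5 % and dawn at 35.8 %.

    starting material + free catalyst ⇌ catalyst intermediate A (K = 3.30 M⁻¹, k = 1770 M⁻¹ min⁻¹)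
    reagent + catalyst intermediate A → catalyst intermediate B (k = 220 M⁻¹ min⁻¹)
    catalyst intermediate B → free catalyst + product (k = 38.3 min⁻¹)
    starting material + catalyst intermediate A → spent catalyst A (k = 0.199 M⁻¹ min⁻¹)
    free catalyst → spent catalyst B (k = 0.0447 min⁻¹)
    free catalyst + impurity → spent catalyst C (k = 20500 M⁻¹ min⁻¹)

Autumn stands at 0.459 on the scale, well away from zero. Catalyst intermediate A meets either reagent, going on to product, or starting material, going to spent catalyst A, which holds 58.3 % of the catalyst at 2.00 h. Taking that loss away lifts the flask's product from 35.4 % to 53.8 %, which is a part of the story. Without that loss autumn's gain falls from 16 points to 4.9 points, at most the largest single effect and not the main reason. Scaled with the reagent charge, n gives 521 for the neighbour flask with 1.00 equiv, whose simulated 59.2 % means 538 turnovers.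

The numbers in the tables are calculated on assumed constants; noise was put on by code.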